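**Retrosynthetic overview**

1. C1–C2 of the side chain (ring CH2 to alkenyl CH): 2-(chloromethyl)-3-methylnaphthoquinone plus the (E)-alkenylalane made by methylalumination of a C31 terminal alkyne, which sets the 2E alkene. Both rings are bought intact in menadione, so no ring is formed at any stage.
2. C13–C14 (B-alkyl Suzuki–Miyaura): a chiral C14 dienyne (C2–C13) plus a C19 all-E alkenyl iodide (C14–C32).
3. Dienyne: (S)-citronellyl bromide supplies the C7 stereocentre and the native 10E alkene. It is propargylated (C4–C5), its E-methyl is oxidised (C12) and the enal is methylenated (C13).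
4. Alkenyl iodide: farnesyl bromide is propargylated, one isoprene unit is added by the proposed one-flask methylalumination / nickel alkylation (C17–C18), then methylalumination / iodination.

Assumption: side-chain carbons are numbered C1 (CH2 on the ring) to C32; the target is the 7R, all-E isomer; compounds 1, 3, 4, 10, 11 and 15 are taken as commercial.

**Route**

Step 1
Reactants: 1 menadione (2-methylnaphthalene-1,4-dione)
Product: 2 2-(chloromethyl)-3-methylnaphthalene-1,4-dione
Conditions: 37% aq. HCHO, HCl (g), AcOH, rt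
Reagents that add atoms: formaldehyde C=O; hydrogen chloride Cl
Why: Blanc-type chloromethylation can only occur at the single unsubstituted quinone carbon and gives the benzylic-type chloride used as electrophile in the last step.

Step 2
Reactants: 3 (S)-citronellyl bromide [(6S)-8-bromo-2,6-dimethyloct-2-ene]; 4 triisopropyl(prop-1-yn-1-yl)silane
Product: 6 triisopropyl[(6R)-6,10-dimethylundec-9-en-1-yn-1-yl]silane, via lithiated silylpropyne 5 (not isolated)
Conditions: 4, n-BuLi, THF, −20 °C; then 3, DMPU, −20 °C → rt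
Reagents that add atoms: none
Why: SN2 alkylation of the propargyllithium (the bulky silyl group suppresses allene formation) builds C4–C5 without touching the stereocentre, which is taken from the chiral pool; the descriptor changes from S to R only because the CIP priorities change.

Step 3
Reactants: 6 triisopropyl[(6R)-6,10-dimethylundec-9-en-1-yn-1-yl]silane
Product: 7 (2E,6R)-2,6-dimethyl-11-(triisopropylsilyl)undec-2-en-10-yn-1-ol
Conditions: SeO2 (0.3 equiv), t-BuOOH (3 equiv), salicylic acid (0.1 equiv), CH2Cl2, 0 °C → rt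
Reagents that add atoms: tert-butyl hydroperoxide CC(C)(C)OO; selenium dioxide O=[Se]=O
Why: Riley allylic oxidation (ene reaction, then [2,3]-sigmatropic shift of the allylseleninic acid) hydroxylates only the E-methyl group, so the future 10E alkene keeps its geometry; any over-oxidised enal 8 is carried into step 4.

Step 4
Reactants: 7 (2E,6R)-2,6-dimethyl-11-(triisopropylsilyl)undec-2-en-10-yn-1-ol
Product: 8 (2E,6R)-2,6-dimethyl-11-(triisopropylsilyl)undec-2-en-10-ynal
Conditions: MnO2 (15 equiv), CH2Cl2, rt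
Reagents that add atoms: none
Why: MnO2 oxidises the allylic alcohol selectively to the enal without E/Z isomerisation.

Step 5
Reactants: 8 (2E,6R)-2,6-dimethyl-11-(triisopropylsilyl)undec-2-en-10-ynal
Product: 9 triisopropyl[(6R,9E)-6,10-dimethyldodeca-9,11-dien-1-yn-1-yl]silane
Conditions: Ph3PCH3Br, n-BuLi, THF, 0 °C; then 8, 0 °C → rt
Reagents that add atoms: methyltriphenylphosphonium bromide C[P+](c1ccccc1)(c1ccccc1)c1ccccc1.[Br-]
Why: Wittig methylenation adds C13 and gives the terminal 1,3-diene; the existing trisubstituted E alkene is not involved.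

Step 6
Reactants: 10 (2E,6E)-farnesyl bromide [(2E,6E)-1-bromo-3,7,11-trimethyldodeca-2,6,10-triene]; 11 trimethyl(prop-1-yn-1-yl)silane
Product: 13 trimethyl[(5E,9E)-6,10,14-trimethylpentadeca-5,9,13-trien-1-yn-1-yl]silane, via lithiated silylpropyne 12 (not isolated)
Conditions: 11, n-BuLi, THF, −40 °C; then 10, −78 → 0 °C
Reagents that add atoms: none
Why: SN2 alkylation of the propargyllithium at the primary allylic carbon of farnesyl bromide gives the 1,5-enyne with both E alkenes retained.

Step 7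
Reactants: 13 trimethyl[(5E,9E)-6,10,14-trimethylpentadeca-5,9,13-trien-1-yn-1-yl]silane
Product: 14 (5E,9E)-6,10,14-trimethylpentadeca-5,9,13-trien-1-yne
Conditions: K2CO3, MeOH/THF, rt
Reagents that add atoms: none
Why: base-catalysed methanolysis cleaves only the C(sp)–SiMe3 bond.

Step 8
Reactants: 14 (5E,9E)-6,10,14-trimethylpentadeca-5,9,13-trien-1-yne; 15 (4-bromobut-1-yn-1-yl)trimethylsilane
Product: 17 trimethyl[(5E,9E,13E)-6,10,14,18-tetramethylnonadeca-5,9,13,17-tetraen-1-yn-1-yl]silane, via alkenylalane 16 (not isolated)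
Conditions: AlMe3 (2 equiv), Cp2ZrCl2 (0.25 equiv), ClCH2CH2Cl, rt; evaporate; then 15 (1.3 equiv), NiCl2(dme) (5 mol%), 4,4'-di-tert-butyl-2,2'-bipyridine (6 mol%), THF/NMP, 0 °C → rt
Reagents that add atoms: trimethylaluminium C[Al](C)C
Why: Proposed new method: one-flask zirconium-catalysed methylalumination followed by nickel-catalysed C(sp2)–C(sp3) coupling of the alkenylalane with an unactivated primary alkyl bromide; syn addition of Me–Al across the alkyne (Negishi carboalumination) fixes the E geometry, the alkenyl group passes from aluminium to bipyridine-ligated nickel with retention, monovalent nickel abstracts bromine from 15 to give a primary radical that is captured at nickel, and reductive elimination from trivalent nickel outruns β-hydride elimination to form C17–C18; the closest known reaction types are nickel- and palladium-catalysed alkyl Negishi couplings of alkenylzinc or alkenylzirconium reagents with unactivated alkyl bromides and the nickel-catalysed coupling of such alkenylalanes with benzylic chlorides, while direct alkyl-bromide coupling of a carboalumination-derived alkenylalane has not been described.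

Step 9
Reactants: 17 trimethyl[(5E,9E,13E)-6,10,14,18-tetramethylnonadeca-5,9,13,17-tetraen-1-yn-1-yl]silane
Product: 18 (5E,9E,13E)-6,10,14,18-tetramethylnonadeca-5,9,13,17-tetraen-1-yne
Conditions: K2CO3, MeOH/THF, rt
Reagents that add atoms: none
Why: base-catalysed methanolysis of the alkynylsilane frees the terminal alkyne for the next carboalumination.

Step 10
Reactants: 18 (5E,9E,13E)-6,10,14,18-tetramethylnonadeca-5,9,13,17-tetraen-1-yne
Product: 20 (1E,5E,9E,13E)-1-iodo-2,6,10,14,18-pentamethylnonadeca-1,5,9,13,17-pentaene, via alkenylalane 19 (not isolated)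
Conditions: AlMe3 (2 equiv), Cp2ZrCl2 (0.25 equiv), ClCH2CH2Cl, rt; then I2, THF, −30 → 0 °C
Reagents that add atoms: trimethylaluminium C[Al](C)C; iodine II
Why: Negishi carboalumination (syn methylalumination of the terminal alkyne only) followed by iodinolysis with retention gives the E-trisubstituted alkenyl iodide (typically ≥98% E); the trisubstituted alkenes are inert.

Step 11
Reactants: 9 triisopropyl[(6R,9E)-6,10-dimethyldodeca-9,11-dien-1-yn-1-yl]silane; 20 (1E,5E,9E,13E)-1-iodo-2,6,10,14,18-pentamethylnonadeca-1,5,9,13,17-pentaene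
Product: 22 triisopropyl[(6R,9E,13E,17E,21E,25E)-6,10,14,18,22,26,30-heptamethylhentriaconta-9,13,17,21,25,29-hexaen-1-yn-1-yl]silane, via alkylborane 21 (not isolated)
Conditions: 9, 9-BBN (1.1 equiv), THF, 0 °C → rt; then 20, Pd(dppf)Cl2 (5 mol%), AsPh3 (5 mol%), Cs2CO3, DMF/H2O, rt
Reagents that add atoms: none
Why: 9-BBN adds only to the terminal CH2=CH of the diene (boron on the end carbon) and the B-alkyl Suzuki–Miyaura coupling at zerovalent palladium joins C13 to C14 with retention of the alkenyl geometry; the stereocentre is not touched.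

Step 12
Reactants: 22 triisopropyl[(6R,9E,13E,17E,21E,25E)-6,10,14,18,22,26,30-heptamethylhentriaconta-9,13,17,21,25,29-hexaen-1-yn-1-yl]silane
Product: 23 (6R,9E,13E,17E,21E,25E)-6,10,14,18,22,26,30-heptamethylhentriaconta-9,13,17,21,25,29-hexaen-1-yne
Conditions: TBAF, THF, rt
Reagents that add atoms: none
Why: fluoride-induced desilylation frees the terminal alkyne and leaves the polyene untouched.

Step 13
Reactants: 23 (6R,9E,13E,17E,21E,25E)-6,10,14,18,22,26,30-heptamethylhentriaconta-9,13,17,21,25,29-hexaen-1-yne; 2 2-(chloromethyl)-3-methylnaphthalene-1,4-dione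
Product: 25 2-methyl-3-[(2E,7R,10E,14E,18E,22E,26E)-3,7,11,15,19,23,27,31-octamethyldotriaconta-2,10,14,18,22,26,30-heptaen-1-yl]naphthalene-1,4-dione, via alkenylalane 24 (not isolated)
Conditions: AlMe3 (2 equiv), Cp2ZrCl2 (0.25 equiv), ClCH2CH2Cl, rt; evaporate, THF; then 2 (1.2 equiv), NiCl2(PPh3)2 (3 mol%), n-BuLi (6 mol%), 0 °C → rt
Reagents that add atoms: trimethylaluminium C[Al](C)C
Why: Negishi carboalumination puts methyl on C3 and aluminium on C2 in a syn fashion, and coupling of the alkenylalane with the chloromethylquinone at zerovalent nickel (from NiCl2(PPh3)2 and n-BuLi) proceeds with retention to give the 2E alkene and the C1–C2 bond, the free quinone being tolerated.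

**Compound list**

1 | menadione (2-methylnaphthalene-1,4-dione) | CC1=CC(=O)c2ccccc2C1=O | starting material
2 | 2-(chloromethyl)-3-methylnaphthalene-1,4-dione | CC1=C(CCl)C(=O)c2ccccc2C1=O | intermediate
3 | (S)-citronellyl bromide, (6S)-8-bromo-2,6-dimethyloct-2-ene | CC(C)=CCC[C@H](C)CCBr | starting material
4 | triisopropyl(prop-1-yn-1-yl)silane | CC#C[Si](C(C)C)(C(C)C)C(C)C | starting material
5 | [3-(triisopropylsilyl)prop-2-yn-1-yl]lithium | [Li]CC#C[Si](C(C)C)(C(C)C)C(C)C | intermediate
6 | triisopropyl[(6R)-6,10-dimethylundec-9-en-1-yn-1-yl]silane | CC(C)=CCC[C@H](C)CCCC#C[Si](C(C)C)(C(C)C)C(C)C | intermediate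
7 | (2E,6R)-2,6-dimethyl-11-(triisopropylsilyl)undec-2-en-10-yn-1-ol | OC/C(C)=C/CC[C@H](C)CCCC#C[Si](C(C)C)(C(C)C)C(C)C | intermediate
8 | (2E,6R)-2,6-dimethyl-11-(triisopropylsilyl)undec-2-en-10-ynal | O=C/C(C)=C/CC[C@H](C)CCCC#C[Si](C(C)C)(C(C)C)C(C)C | intermediate
9 | triisopropyl[(6R,9E)-6,10-dimethyldodeca-9,11-dien-1-yn-1-yl]silane | C=C/C(C)=C/CC[C@H](C)CCCC#C[Si](C(C)C)(C(C)C)C(C)C | intermediate
10 | (2E,6E)-farnesyl bromide, (2E,6E)-1-bromo-3,7,11-trimethyldodeca-2,6,10-triene | CC(C)=CCC/C(C)=C/CC/C(C)=C/CBr | starting material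
11 | trimethyl(prop-1-yn-1-yl)silane | CC#C[Si](C)(C)C | starting material
12 | [3-(trimethylsilyl)prop-2-yn-1-yl]lithium | [Li]CC#C[Si](C)(C)C | intermediate
13 | trimethyl[(5E,9E)-6,10,14-trimethylpentadeca-5,9,13-trien-1-yn-1-yl]silane | CC(C)=CCC/C(C)=C/CC/C(C)=C/CCC#C[Si](C)(C)C | intermediate
14 | (5E,9E)-6,10,14-trimethylpentadeca-5,9,13-trien-1-yne | CC(C)=CCC/C(C)=C/CC/C(C)=C/CCC#C | intermediate
15 | (4-bromobut-1-yn-1-yl)trimethylsilane | C[Si](C)(C)C#CCCBr | starting material
16 | dimethyl[(1E,5E,9E)-2,6,10,14-tetramethylpentadeca-1,5,9,13-tetraen-1-yl]alumane | CC(C)=CCC/C(C)=C/CC/C(C)=C/CC/C(C)=C/[Al](C)C | intermediate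
17 | trimethyl[(5E,9E,13E)-6,10,14,18-tetramethylnonadeca-5,9,13,17-tetraen-1-yn-1-yl]silane | CC(C)=CCC/C(C)=C/CC/C(C)=C/CC/C(C)=C/CCC#C[Si](C)(C)C | intermediate
18 | (5E,9E,13E)-6,10,14,18-tetramethylnonadeca-5,9,13,17-tetraen-1-yne | CC(C)=CCC/C(C)=C/CC/C(C)=C/CC/C(C)=C/CCC#C | intermediate
19 | dimethyl[(1E,5E,9E,13E)-2,6,10,14,18-pentamethylnonadeca-1,5,9,13,17-pentaen-1-yl]alumane | CC(C)=CCC/C(C)=C/CC/C(C)=C/CC/C(C)=C/CC/C(C)=C/[Al](C)C | intermediate
20 | (1E,5E,9E,13E)-1-iodo-2,6,10,14,18-pentamethylnonadeca-1,5,9,13,17-pentaene | CC(C)=CCC/C(C)=C/CC/C(C)=C/CC/C(C)=C/CC/C(C)=C/I | intermediate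
21 | 9-[(3E,7R)-3,7-dimethyl-12-(triisopropylsilyl)dodec-3-en-11-yn-1-yl]-9-borabicyclo[3.3.1]nonane | B1(CC/C(C)=C/CC[C@H](C)CCCC#C[Si](C(C)C)(C(C)C)C(C)C)C2CCCC1CCC2 | intermediate
22 | triisopropyl[(6R,9E,13E,17E,21E,25E)-6,10,14,18,22,26,30-heptamethylhentriaconta-9,13,17,21,25,29-hexaen-1-yn-1-yl]silane | CC(C)=CCC/C(C)=C/CC/C(C)=C/CC/C(C)=C/CC/C(C)=C/CC/C(C)=C/CC[C@H](C)CCCC#C[Si](C(C)C)(C(C)C)C(C)C | intermediate
23 | (6R,9E,13E,17E,21E,25E)-6,10,14,18,22,26,30-heptamethylhentriaconta-9,13,17,21,25,29-hexaen-1-yne | CC(C)=CCC/C(C)=C/CC/C(C)=C/CC/C(C)=C/CC/C(C)=C/CC/C(C)=C/CC[C@H](C)CCCC#C | intermediate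
24 | dimethyl[(1E,6R,9E,13E,17E,21E,25E)-2,6,10,14,18,22,26,30-octamethylhentriaconta-1,9,13,17,21,25,29-heptaen-1-yl]alumane | CC(C)=CCC/C(C)=C/CC/C(C)=C/CC/C(C)=C/CC/C(C)=C/CC/C(C)=C/CC[C@H](C)CCC/C(C)=C/[Al](C)C | intermediate
25 | 2-methyl-3-[(2E,7R,10E,14E,18E,22E,26E)-3,7,11,15,19,23,27,31-octamethyldotriaconta-2,10,14,18,22,26,30-heptaen-1-yl]naphthalene-1,4-dione (CNP0107344.1) | CC(C)=CCC/C(C)=C/CC/C(C)=C/CC/C(C)=C/CC/C(C)=C/CC/C(C)=C/CC[C@H](C)CCC/C(C)=C/CC1=C(C)C(=O)c2ccccc2C1=O | target

**Step count and risks**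

Total step count: 13. Longest linear sequence: 8 steps (10 to 25, steps 6 to 13). The chiral branch (3 to 25) is 7 steps, and step 1 is a one-step side branch.

The three steps most likely to fail:

Step 8, the proposed new coupling. The risks are slow alkenyl transfer from aluminium to nickel, competing methyl transfer and β-hydride loss from the alkylnickel species. The fallback uses known chemistry only, sets out from 14 and comes back at 17. Compound 14 is carboaluminated as before, but alane 16 is quenched with I2 to isolate (1E,5E,9E)-1-iodo-2,6,10,14-tetramethylpentadeca-1,5,9,13-tetraene F1. Separately, zinc dust (LiCl, THF) is inserted into 15 to give bromo[4-(trimethylsilyl)but-3-yn-1-yl]zinc F2. A Pd(PPh3)4-catalysed Negishi alkyl–alkenyl coupling of F1 with F2 in THF then gives 17. The roles of the partners are reversed relative to step 8: the alkenyl unit is the electrophile and the alkyl unit the nucleophile.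

Step 3, the SeO2 allylic oxidation. The risks are a modest yield, over-oxidation and some attack at the propargylic CH2. The fallback sets out from 6 and comes back at 8, bypassing 7 and step 4. The alkene of 6 is cleaved by ozonolysis (1 equiv O3, CH2Cl2/MeOH, −78 °C, then Me2S; the silyl alkyne reacts far more slowly) to give (R)-4-methyl-9-(triisopropylsilyl)non-8-ynal F3. Wittig olefination of F3 with the stabilised ylide 2-(triphenylphosphoranylidene)propanal (toluene, 90 °C) rebuilds the E-enal 8 (E:Z typically ≥95:5; the minor Z isomer is removed by chromatography at this small-molecule stage).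

Step 11, the hydroboration / B-alkyl Suzuki union of the two advanced fragments. The risks are incomplete or unselective hydroboration of the diene and slow B-alkyl transmetalation. The fallback sets out from 9 and 20 and comes back at 22; it makes the alkyl partner the electrophile. Borane 21 is oxidised (NaOH, H2O2) to (3E,7R)-3,7-dimethyl-12-(triisopropylsilyl)dodec-3-en-11-yn-1-ol F4, which is converted (I2, PPh3, imidazole, Appel-type) into triisopropyl[(6R,9E)-12-iodo-6,10-dimethyldodec-9-en-1-yn-1-yl]silane F5. Iodide 20 is treated with t-BuLi (2 equiv, −78 °C) to give [(1E,5E,9E,13E)-2,6,10,14,18-pentamethylnonadeca-1,5,9,13,17-pentaen-1-yl]lithium F6, which ZnCl2 converts into chloro[(1E,5E,9E,13E)-2,6,10,14,18-pentamethylnonadeca-1,5,9,13,17-pentaen-1-yl]zinc F7. An alkyl-electrophile Negishi coupling of F5 with F7 (Pd2(dba)3, P(c-C5H9)3, N-methylimidazole, THF/NMP, 80 °C) gives 22.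

**Further compounds**

F1 | step 8 | (1E,5E,9E)-1-iodo-2,6,10,14-tetramethylpentadeca-1,5,9,13-tetraene | CC(C)=CCC/C(C)=C/CC/C(C)=C/CC/C(C)=C/I
F2 | step 8 | bromo[4-(trimethylsilyl)but-3-yn-1-yl]zinc | C[Si](C)(C)C#CCC[Zn]Br
F3 | step 3 | (R)-4-methyl-9-(triisopropylsilyl)non-8-ynal | O=CCC[C@H](C)CCCC#C[Si](C(C)C)(C(C)C)C(C)C
F4 | step 11 | (3E,7R)-3,7-dimethyl-12-(triisopropylsilyl)dodec-3-en-11-yn-1-ol | OCC/C(C)=C/CC[C@H](C)CCCC#C[Si](C(C)C)(C(C)C)C(C)C
F5 | step 11 | triisopropyl[(6R,9E)-12-iodo-6,10-dimethyldodec-9-en-1-yn-1-yl]silane | ICC/C(C)=C/CC[C@H](C)CCCC#C[Si](C(C)C)(C(C)C)C(C)C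
F6 | step 11 | [(1E,5E,9E,13E)-2,6,10,14,18-pentamethylnonadeca-1,5,9,13,17-pentaen-1-yl]lithium | CC(C)=CCC/C(C)=C/CC/C(C)=C/CC/C(C)=C/CC/C(C)=C/[Li]
F7 | step 11 | chloro[(1E,5E,9E,13E)-2,6,10,14,18-pentamethylnonadeca-1,5,9,13,17-pentaen-1-yl]zinc | CC(C)=CCC/C(C)=C/CC/C(C)=C/CC/C(C)=C/CC/C(C)=C/[Zn]Cl
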